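**Strategy.** Everything rests on cutting the trisubstituted C1=C8a alkene of the octahydronaphthalene, endocyclic in ring A (C1–C4, C4a, C8a) and exocyclic to ring B (C4a–C8a). C8a is the carbonyl carbon of a carvone-derived ring B, and C1 is a vinyl CH on the quaternary C2. In one operation a stoichiometric molybdenum alkylidene turns that vinyl group into a carbene that olefinates the ketone, closing ring A by ring-closing carbonyl–olefin metathesis. The precursor is a monocyclic keto diene, assembled by alkylating the kinetic enolate of (2R,5S)-dihydrocarvone with an iodide whose benzylic and quaternary stereocentres were set inside a temporary dihydrocoumarin ring.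

Key step: step 10

Remark: bicyclic locants are C1 (alkene CH), C2 (quaternary C), C4a (sp3 ring-fusion CH), C5 (carbinol-bearing C), C8 (methyl-bearing C), C8a (sp2 ring-fusion C); all reagents named in the Conditions lines are taken as purchased, and the antipode of the copper ligand that gives the 4S product is used.

Step 1
Reactants: 1 5,7-dimethoxycoumarin
Product: 2 (4S)-5,7-dimethoxy-4-(2-methylpropyl)-3,4-dihydro-2H-chromen-2-one
Conditions: i-BuMgBr, CuBr·SMe2 (5 mol %), Josiphos-type ferrocenyl diphosphine (6 mol %), t-BuOMe–CH2Cl2, −75 °C; then 1 M HCl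
Reagents that add atoms: isobutylmagnesium bromide, CC(C)C[Mg]Br
Why: Copper-catalysed asymmetric conjugate addition of a Grignard reagent to a coumarin, in which the chiral diphosphine complex of monovalent copper delivers isobutyl to one face of C4 and so sets the benzylic stereocentre (4S).

Step 2
Reactants: 2 (4S)-5,7-dimethoxy-4-(2-methylpropyl)-3,4-dihydro-2H-chromen-2-one
Product: 3 (3S,4S)-3-[2-(tert-butyldimethylsilyloxy)ethyl]-5,7-dimethoxy-4-(2-methylpropyl)-3,4-dihydro-2H-chromen-2-one (3,4-trans)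
Conditions: LiN(i-Pr)2, THF, −78 °C; then ICH2CH2OSiMe2t-Bu, DMPU, −78 to 0 °C
Reagents that add atoms: tert-butyl(2-iodoethoxy)dimethylsilane, CC(C)(C)[Si](C)(C)OCCI
Why: Lithium enolate alkylation in which peri strain with the 5-methoxy group holds the 4-isobutyl group pseudoaxial, so the iodide is attacked from the opposite face to give the 3,4-trans lactone (the C3 configuration is rewritten in step 3).

Step 3
Reactants: 3 (3S,4S)-3-[2-(tert-butyldimethylsilyloxy)ethyl]-5,7-dimethoxy-4-(2-methylpropyl)-3,4-dihydro-2H-chromen-2-one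
Product: 4 (3R,4R)-3-[2-(tert-butyldimethylsilyloxy)ethyl]-5,7-dimethoxy-3-methyl-4-(2-methylpropyl)-3,4-dihydro-2H-chromen-2-one (methyl trans to isobutyl)
Conditions: LiN(i-Pr)2, THF, −78 °C; then MeI, −78 to −20 °C
Reagents that add atoms: iodomethane, CI
Why: Second enolate alkylation under substrate control (1,2-induction in the temporary lactone ring), in which iodomethane enters anti to the pseudoaxial isobutyl group and fixes the quaternary centre with methyl trans and the silyloxyethyl arm cis to isobutyl.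

Step 4
Reactants: 4 (3R,4R)-3-[2-(tert-butyldimethylsilyloxy)ethyl]-5,7-dimethoxy-3-methyl-4-(2-methylpropyl)-3,4-dihydro-2H-chromen-2-one
Product: 6 (3R)-3-methyl-3-[(1R)-3-methyl-1-(2,4,6-trimethoxyphenyl)butyl]oxolan-2-one, via ring-switched phenol lactone 5 (not isolated)
Conditions: Bu4NF, THF, 0 °C to rt; then MeI, rt
Reagents that add atoms: iodomethane, CI
Why: Fluoride desilylation frees a primary alkoxide that attacks the aryl ester (5-exo-trig translactonisation) and expels the phenoxide, which is O-methylated in the same flask (Williamson ether synthesis) without touching a stereocentre.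

Step 5
Reactants: 6 (3R)-3-methyl-3-[(1R)-3-methyl-1-(2,4,6-trimethoxyphenyl)butyl]oxolan-2-one
Product: 7 (3R)-3-methyl-3-[(1R)-3-methyl-1-(2,4,6-trimethoxyphenyl)butyl]oxolan-2-ol (mixture of anomers)
Conditions: i-Bu2AlH, CH2Cl2, −78 °C; aq. potassium sodium tartrate
Reagents that add atoms: none
Why: Partial reduction of a lactone with i-Bu2AlH should stop at the lactol because the tetrahedral aluminium acetal survives at −78 °C.

Step 6
Reactants: 7 (3R)-3-methyl-3-[(1R)-3-methyl-1-(2,4,6-trimethoxyphenyl)butyl]oxolan-2-ol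
Product: 8 (3S,4S)-3-ethenyl-3,6-dimethyl-4-(2,4,6-trimethoxyphenyl)heptan-1-ol
Conditions: Ph3PCH3Br, KOt-Bu, THF, 0 to 65 °C
Reagents that add atoms: methyltriphenylphosphonium bromide, C[P+](c1ccccc1)(c1ccccc1)c1ccccc1.[Br-]
Why: Wittig methylenation of the open hydroxy aldehyde form of the lactol should give the vinyl group on the quaternary carbon and free the primary alcohol, and the aldehyde has no α-hydrogen that could epimerise.

Step 7
Reactants: 8 (3S,4S)-3-ethenyl-3,6-dimethyl-4-(2,4,6-trimethoxyphenyl)heptan-1-ol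
Product: 9 2-[(3S,4S)-3-ethenyl-1-iodo-3,6-dimethylheptan-4-yl]-1,3,5-trimethoxybenzene
Conditions: I2, PPh3, imidazole, CH2Cl2, 0 °C to rt
Reagents that add atoms: iodine, II
Why: Appel-type iodination should convert the primary alcohol into the iodide by SN2 displacement at an unhindered carbon.

Step 8
Reactants: 10 (S)-(+)-carvone
Product: 11 (2R,5S)-2-methyl-5-(prop-1-en-2-yl)cyclohexan-1-one (cis-dihydrocarvone)
Conditions: Old Yellow Enzyme 1 (wild-type ene-reductase), NADP+ (cat.), glucose dehydrogenase, D-glucose, phosphate buffer pH 7, 30 °C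
Reagents that add atoms: none
Why: Flavin-dependent ene-reductase reduction adds hydride to C3 and a proton to C2 under enzyme control, giving the 2R (cis, less stable) epimer that chemical reductions do not favour, while C5 comes from carvone.

Step 9
Reactants: 11 (2R,5S)-2-methyl-5-(prop-1-en-2-yl)cyclohexan-1-one; 9 2-[(3S,4S)-3-ethenyl-1-iodo-3,6-dimethylheptan-4-yl]-1,3,5-trimethoxybenzene
Product: 12 (2R,3S,6R)-2-[(3S,4S)-3-ethenyl-3,6-dimethyl-4-(2,4,6-trimethoxyphenyl)heptyl]-6-methyl-3-(prop-1-en-2-yl)cyclohexan-1-one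
Conditions: 11 (1.8 equiv), LiN(i-Pr)2 (1.9 equiv), THF, −78 °C; then 9 (1.0 equiv), DMPU, −78 to −20 °C; cold aq. NH4Cl
Reagents that add atoms: none
Why: Kinetic enolate alkylation, in which the amide base removes a proton only from the CH2 α-carbon of 11 and the iodide is attacked on the face opposite both the neighbouring isopropenyl group and the cis methyl group, should give the 2,3-trans product with the axial methyl centre untouched.

Step 10
Reactants: 12 (2R,3S,6R)-2-[(3S,4S)-3-ethenyl-3,6-dimethyl-4-(2,4,6-trimethoxyphenyl)heptyl]-6-methyl-3-(prop-1-en-2-yl)cyclohexan-1-one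
Product: 14 2-[(1S)-1-[(2S,4aR,5S,8R)-2,8-dimethyl-5-(prop-1-en-2-yl)-2,3,4,4a,5,6,7,8-octahydronaphthalen-2-yl]-3-methylbutyl]-1,3,5-trimethoxybenzene, via molybdenum alkylidene 13 (not isolated)
Conditions: Mo(=CHCMe2Ph)(=N-2,6-i-Pr2C6H3)[OCMe(CF3)2]2 (1.1 equiv), C6H6, 25 to 50 °C, glove box
Reagents that add atoms: none
Why: The molybdenum neophylidene first undergoes cross-metathesis with the only monosubstituted alkene, the vinyl group on the quaternary carbon, to give alkylidene 13 and 3-methyl-3-phenylbut-1-ene; 13 then adds across the ketone C=O in a [2+2] fashion and the oxamolybdacyclobutane collapses to the C1=C8a alkene and a molybdenum oxo complex. The closest known reaction type is the stoichiometric ring-closing carbonyl–olefin metathesis of olefinic ketones with molybdenum imido alkylidenes (olefin metathesis followed by Wittig-like carbonyl olefination). Ring A closes in a 6-exo-trig sense, the alkylidene carbon attacking the carbonyl carbon whose C=O bond lies outside the new ring. No stereocentre is created and the alkene geometry is fixed by the ring. The step needs chemoselectivity, which the substrate should secure because the 1,1-disubstituted isopropenyl group cannot take up the alkylidene and a seven-membered closure onto it is slower than the irreversible six-membered carbonyl olefination; it also needs retention of the two ketone α-stereocentres, which the neutral, non-basic conditions provide.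

Step 11
Reactants: 14 2-[(1S)-1-[(2S,4aR,5S,8R)-2,8-dimethyl-5-(prop-1-en-2-yl)-2,3,4,4a,5,6,7,8-octahydronaphthalen-2-yl]-3-methylbutyl]-1,3,5-trimethoxybenzene
Product: 15 2-[(1S)-1-[(2S,4aR,5S,8R)-5-(2-hydroxypropan-2-yl)-2,8-dimethyl-2,3,4,4a,5,6,7,8-octahydronaphthalen-2-yl]-3-methylbutyl]-1,3,5-trimethoxybenzene
Conditions: Co(acac)2 (cat.), PhSiH3, O2 (1 atm), THF–i-PrOH, rt; then aq. Na2S2O3
Reagents that add atoms: dioxygen, O=O
Why: Mukaiyama hydration (cobalt-catalysed hydrogen-atom transfer, then oxygen trapping of the tertiary radical) is Markovnikov-selective and should prefer the 1,1-disubstituted isopropenyl group over the hindered trisubstituted ring alkene, forming no stereocentre.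

Step 12
Reactants: 15 2-[(1S)-1-[(2S,4aR,5S,8R)-5-(2-hydroxypropan-2-yl)-2,8-dimethyl-2,3,4,4a,5,6,7,8-octahydronaphthalen-2-yl]-3-methylbutyl]-1,3,5-trimethoxybenzene
Product: 17 5-[(1S)-1-[(2S,4aR,5S,8R)-5-(2-hydroxypropan-2-yl)-2,8-dimethyl-2,3,4,4a,5,6,7,8-octahydronaphthalen-2-yl]-3-methylbutyl]-2,4,6-trimethoxybenzene-1,3-dicarbaldehyde, via lithium hemiaminal alkoxide 16 (not isolated)
Conditions: n-BuLi, TMEDA, THF, 0 °C; DMF, −78 °C; then n-BuLi, 0 °C; DMF, −78 °C to rt; 1 M HCl work-up
Reagents that add atoms: N,N-dimethylformamide, CN(C)C=O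
Why: Directed ortho-metalation, in which each remaining aryl hydrogen lies between two methoxy groups and is lithiated by n-BuLi, DMF gives a lithium hemiaminal alkoxide that masks the first aldehyde in the flask, and a second lithiation–formylation installs the other formyl group.

Step 13
Reactants: 17 5-[(1S)-1-[(2S,4aR,5S,8R)-5-(2-hydroxypropan-2-yl)-2,8-dimethyl-2,3,4,4a,5,6,7,8-octahydronaphthalen-2-yl]-3-methylbutyl]-2,4,6-trimethoxybenzene-1,3-dicarbaldehyde
Product: 18 5-[(1S)-1-[(2S,4aR,5S,8R)-5-(2-hydroxypropan-2-yl)-2,8-dimethyl-2,3,4,4a,5,6,7,8-octahydronaphthalen-2-yl]-3-methylbutyl]-2,4,6-trihydroxybenzene-1,3-dicarbaldehyde (target)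
Conditions: 4-MeC6H4SNa (excess), HMPA–toluene, 110 °C; then 1 M HCl
Reagents that add atoms: none
Why: Nucleophilic demethylation (SN2 at methyl by the arenethiolate) should remove all three methyl groups because each methoxy group is ortho to a formyl group, and the basic medium leaves the tertiary alcohol and the alkene alone.

**Compound list**

1 | 5,7-dimethoxycoumarin (5,7-dimethoxy-2H-chromen-2-one) | O=c1ccc2c(OC)cc(OC)cc2o1 | starting material
2 | (4S)-5,7-dimethoxy-4-(2-methylpropyl)-3,4-dihydro-2H-chromen-2-one | O=C1C[C@H](CC(C)C)c2c(OC)cc(OC)cc2O1 | intermediate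
3 | (3S,4S)-3-[2-(tert-butyldimethylsilyloxy)ethyl]-5,7-dimethoxy-4-(2-methylpropyl)-3,4-dihydro-2H-chromen-2-one | O=C1[C@@H](CCO[Si](C)(C)C(C)(C)C)[C@H](CC(C)C)c2c(OC)cc(OC)cc2O1 | intermediate
4 | (3R,4R)-3-[2-(tert-butyldimethylsilyloxy)ethyl]-5,7-dimethoxy-3-methyl-4-(2-methylpropyl)-3,4-dihydro-2H-chromen-2-one | O=C1[C@](C)(CCO[Si](C)(C)C(C)(C)C)[C@H](CC(C)C)c2c(OC)cc(OC)cc2O1 | intermediate
5 | (3R)-3-[(1R)-1-(2-hydroxy-4,6-dimethoxyphenyl)-3-methylbutyl]-3-methyloxolan-2-one (formed as its tetrabutylammonium phenoxide) | O=C1OCC[C@]1(C)[C@H](CC(C)C)c1c(O)cc(OC)cc1OC | intermediate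
6 | (3R)-3-methyl-3-[(1R)-3-methyl-1-(2,4,6-trimethoxyphenyl)butyl]oxolan-2-one | O=C1OCC[C@]1(C)[C@H](CC(C)C)c1c(OC)cc(OC)cc1OC | intermediate
7 | (3R)-3-methyl-3-[(1R)-3-methyl-1-(2,4,6-trimethoxyphenyl)butyl]oxolan-2-ol (anomeric mixture) | OC1OCC[C@]1(C)[C@H](CC(C)C)c1c(OC)cc(OC)cc1OC | intermediate
8 | (3S,4S)-3-ethenyl-3,6-dimethyl-4-(2,4,6-trimethoxyphenyl)heptan-1-ol | OCC[C@@](C)(C=C)[C@H](CC(C)C)c1c(OC)cc(OC)cc1OC | intermediate
9 | 2-[(3S,4S)-3-ethenyl-1-iodo-3,6-dimethylheptan-4-yl]-1,3,5-trimethoxybenzene | ICC[C@@](C)(C=C)[C@H](CC(C)C)c1c(OC)cc(OC)cc1OC | intermediate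
10 | (S)-(+)-carvone | O=C1C(C)=CC[C@H](C(C)=C)C1 | starting material
11 | (2R,5S)-2-methyl-5-(prop-1-en-2-yl)cyclohexan-1-one | O=C1[C@H](C)CC[C@H](C(C)=C)C1 | intermediate
12 | (2R,3S,6R)-2-[(3S,4S)-3-ethenyl-3,6-dimethyl-4-(2,4,6-trimethoxyphenyl)heptyl]-6-methyl-3-(prop-1-en-2-yl)cyclohexan-1-one | O=C1[C@H](C)CC[C@H](C(C)=C)[C@H]1CC[C@@](C)(C=C)[C@H](CC(C)C)c1c(OC)cc(OC)cc1OC | intermediate
13 | molybdenum alkylidene of 12 (the vinyl CH2 replaced by the Mo(=N-2,6-i-Pr2C6H3)[OCMe(CF3)2]2 fragment, stereocentres as in 12) | O=C1[C@H](C)CC[C@H](C(C)=C)[C@H]1CC[C@@](C)(C=[Mo](=Nc1c(C(C)C)cccc1C(C)C)(OC(C)(C(F)(F)F)C(F)(F)F)OC(C)(C(F)(F)F)C(F)(F)F)[C@H](CC(C)C)c1c(OC)cc(OC)cc1OC | intermediate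
14 | 2-[(1S)-1-[(2S,4aR,5S,8R)-2,8-dimethyl-5-(prop-1-en-2-yl)-2,3,4,4a,5,6,7,8-octahydronaphthalen-2-yl]-3-methylbutyl]-1,3,5-trimethoxybenzene | CC(C)C[C@H](c1c(OC)cc(OC)cc1OC)[C@]1(C)C=C2[C@H](C)CC[C@H](C(C)=C)[C@H]2CC1 | intermediate
15 | 2-[(1S)-1-[(2S,4aR,5S,8R)-5-(2-hydroxypropan-2-yl)-2,8-dimethyl-2,3,4,4a,5,6,7,8-octahydronaphthalen-2-yl]-3-methylbutyl]-1,3,5-trimethoxybenzene | CC(C)C[C@H](c1c(OC)cc(OC)cc1OC)[C@]1(C)C=C2[C@H](C)CC[C@H](C(C)(C)O)[C@H]2CC1 | intermediate
16 | dilithium salt of the monoformyl hemiaminal of 15 (aryl CH(OLi)NMe2 at one free ring position, tertiary alkoxide lithiated; hemiaminal carbon unassigned) | CC(C)C[C@H](c1c(OC)cc(OC)c(C([O-])N(C)C)c1OC)[C@]1(C)C=C2[C@H](C)CC[C@H](C(C)(C)[O-])[C@H]2CC1.[Li+].[Li+] | intermediate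
17 | 5-[(1S)-1-[(2S,4aR,5S,8R)-5-(2-hydroxypropan-2-yl)-2,8-dimethyl-2,3,4,4a,5,6,7,8-octahydronaphthalen-2-yl]-3-methylbutyl]-2,4,6-trimethoxybenzene-1,3-dicarbaldehyde | CC(C)C[C@H](c1c(OC)c(C=O)c(OC)c(C=O)c1OC)[C@]1(C)C=C2[C@H](C)CC[C@H](C(C)(C)O)[C@H]2CC1 | intermediate
18 | 5-[(1S)-1-[(2S,4aR,5S,8R)-5-(2-hydroxypropan-2-yl)-2,8-dimethyl-2,3,4,4a,5,6,7,8-octahydronaphthalen-2-yl]-3-methylbutyl]-2,4,6-trihydroxybenzene-1,3-dicarbaldehyde | CC(C)C[C@H](c1c(O)c(C=O)c(O)c(C=O)c1O)[C@]1(C)C=C2[C@H](C)CC[C@H](C(C)(C)O)[C@H]2CC1 | target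

**Step count.** Total: 13 steps. Longest linear sequence: 12 steps (steps 1–7, then 9–13).

**Steps most likely to fail**

Step 10 (key step). Alkylidene transfer to the hindered vinyl group on the quaternary carbon may be slow, so that direct olefination of the ketone by the neophylidene, or ring closure onto the isopropenyl group, competes. The fallback sets out from compound 12. Takai–Lombardo methylenation (Zn, CH2Br2, TiCl4, THF–CH2Cl2, 0 °C; non-basic, so the α-methyl centre is kept) should give the methylidene triene F1. Ring-closing olefin metathesis with the second-generation Hoveyda–Grubbs catalyst (toluene, 80 °C, loss of ethene) should then close the same six-membered ring in preference to the seven-membered alternative and comes back to the route at compound 14.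

Step 9. The SN2 reaction of the unactivated iodide may be slow, so that proton transfer between product and enolate equilibrates the enolate and brings polyalkylation and epimerisation of the axial methyl centre. The fallback sets out from compound 11. Condensation with 1,1-dimethylhydrazine (no acid, rt) should give the N,N-dimethylhydrazone F2. Its lithium aza-enolate (LiN(i-Pr)2, THF, 0 °C) is alkylated by 9 at the CH2 α-carbon, anti to the isopropenyl group, to give the alkylated hydrazone F3. Buffered cleavage (aq. CuCl2, THF, pH 7) comes back to the route at compound 12.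

Step 12. The second ortho-lithiation may stall next to the lithium hemiaminal alkoxide or be overtaken by allylic deprotonation, leaving mixtures of mono- and dialdehyde. The fallback sets out from compound 15. Electrophilic aromatic bromination (N-bromosuccinimide, 2.1 equiv, MeCN, −20 °C) should give the dibromide F4. Bromine–lithium exchange (MeLi for the alcohol, then t-BuLi, THF, −78 °C) followed by DMF comes back to the route at compound 17.

**Further compounds**

F1 | step 10 | methylidene triene: compound 12 with the ketone C=O replaced by C=CH2, all stereocentres as in 12 | C=C1[C@H](C)CC[C@H](C(C)=C)[C@H]1CC[C@@](C)(C=C)[C@H](CC(C)C)c1c(OC)cc(OC)cc1OC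
F2 | step 9 | N,N-dimethylhydrazone of 11 (NMe2 anti to the methyl-bearing α-carbon) | CN(C)/N=C1/[C@H](C)CC[C@H](C(C)=C)C1
F3 | step 9 | N,N-dimethylhydrazone of 12 (as formed, NMe2 on the side of the newly alkylated α-carbon) | CN(C)/N=C1/[C@H](C)CC[C@H](C(C)=C)[C@H]1CC[C@@](C)(C=C)[C@H](CC(C)C)c1c(OC)cc(OC)cc1OC
F4 | step 12 | dibromide: compound 15 with bromine at both free positions of the trimethoxyphenyl ring | CC(C)C[C@H](c1c(OC)c(Br)c(OC)c(Br)c1OC)[C@]1(C)C=C2[C@H](C)CC[C@H](C(C)(C)O)[C@H]2CC1
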